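**Retrosynthetic overview**

1. Target 20 is ring A, a 2,5-dihydroxy-1,4-benzoquinone (carbonyls C1 and C4, hydroxyls C2 and C5, hydrogen on C6) carrying an (E)-nonadec-14-enyl chain on C3. It is unmasked from diethoxyquinone 18 by hydrolysis, and 18 comes from 4-methoxyphenol 17 by oxidation.
2. The strategy rests on the way each ring-A atom of 17 maps onto a chromium benzannulation: C4 is a carbene carbon (OMe), C5–C6 a 1-ethoxyvinyl group, C2–C3 the two carbons of an ynol ether (OEt on C2, chain on C3) and C1 a CO ligand. Bonds C3–C4, C1–C2 and C1–C6 form in one step.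
3. Ynol ether 10 comes from lithium ethoxyacetylide and the C19 iodide 7. Iodide 7 comes from the C14 Grignard reagent of myristelaidic acid 1 (E-olefin already in place) and 1-bromo-5-chloropentane under copper catalysis.
4. Carbene complex 15 comes from ethyl vinyl ether (α-lithiation), Cr(CO)6 and Me3OBF4.
5. Ring A is the only ring and is formed in step 7; the E double bond is carried through untouched.

Key step: step 7

Remark: ring-A locants follow the 1,4-benzoquinone numbering above for all precursors; the target has no stereocentre, and its only stereochemical element, the E double bond at C14′=C15′ of the chain, is bought with acid 1.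

**Route**

Step 1
Reactants: 1 myristelaidic acid [(E)-tetradec-9-enoic acid]
Product: 2 (E)-tetradec-9-en-1-ol
Conditions: LiAlH4, THF, 0 → 20 °C; then aq. potassium sodium tartrate
Reagents that add atoms: none
Why: Hydride reduction of a carboxylic acid to the primary alcohol; LiAlH4 does not touch an isolated, non-conjugated olefin.

Step 2
Reactants: 2 (E)-tetradec-9-en-1-ol
Product: 3 (E)-14-bromotetradec-5-ene [= (E)-1-bromotetradec-9-ene]
Conditions: CBr4, PPh3, CH2Cl2, 0 → 20 °C
Reagents that add atoms: carbon tetrabromide, BrC(Br)(Br)Br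
Why: Appel bromination replaces the primary hydroxyl by SN2 attack of bromide on the oxyphosphonium under neutral conditions that leave the olefin alone.

Step 3
Reactants: 3 (E)-14-bromotetradec-5-ene; 4 1-bromo-5-chloropentane
Product: 6 (E)-19-chlorononadec-5-ene [= (E)-1-chlorononadec-14-ene], via (E)-tetradec-9-enylmagnesium bromide 5 (not isolated)
Conditions: Mg, THF, 40 °C; then 4 (1.5 equiv), Li2CuCl4 (3 mol %), THF, −10 → 20 °C
Reagents that add atoms: magnesium, [Mg] (held only in 5)
Why: Copper-catalysed cross-coupling of a primary alkyl Grignard reagent with a primary alkyl bromide; the C–Br bond of 4 reacts far faster than its C–Cl bond, so the five-carbon extension should stop at the monochloride.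

Step 4
Reactants: 6 (E)-19-chlorononadec-5-ene
Product: 7 (E)-19-iodononadec-5-ene [= (E)-1-iodononadec-14-ene]
Conditions: NaI, butan-2-one, 80 °C
Reagents that add atoms: sodium iodide, [Na+].[I-]
Why: Finkelstein halide exchange, driven by precipitation of NaCl, turns the sluggish chloride into the iodide needed for the next SN2 alkylation.

Step 5
Reactants: 7 (E)-19-iodononadec-5-ene; 8 ethoxyacetylene
Product: 10 (E)-1-ethoxyhenicos-16-en-1-yne, via lithium ethoxyacetylide 9 (not isolated)
Conditions: 8 (3 equiv), n-BuLi, THF, −78 °C; then 7, HMPA, −78 → 20 °C; aq. NaHCO3 work-up, Et3N-deactivated silica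
Reagents that add atoms: n-butyllithium, [Li]CCCC (lithium held only in 9)
Why: SN2 alkylation of a lithium alkoxyacetylide with a primary iodide in THF/HMPA is the standard route to 1-alkoxyalk-1-ynes; excess acetylide offsets its modest nucleophilicity, and the basic work-up protects the acid-labile ynol ether.

Step 6
Reactants: 11 ethyl vinyl ether; 12 chromium hexacarbonyl Cr(CO)6
Product: 15 pentacarbonyl[(1-ethoxyvinyl)(methoxy)carbene]chromium, via 1-ethoxyvinyllithium 13 (not isolated), via lithium pentacarbonyl(2-ethoxyacryloyl)chromate 14 (not isolated)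
Conditions: 11, t-BuLi, THF, −78 → 0 °C; 12, Et2O, 0 → 20 °C; evaporate; then Me3OBF4, CH2Cl2, 0 °C
Reagents that add atoms: tert-butyllithium, [Li]C(C)(C)C (lithium held only in 13 or 14); trimethyloxonium tetrafluoroborate, C[O+](C)C.F[B-](F)(F)F
Why: Fischer carbene synthesis: the α-lithiated enol ether adds to a CO ligand of Cr(CO)6 and the acyl chromate is O-methylated by the hard oxonium salt; the α-ethoxy substituent on the vinyl group should keep this acrylate-like complex from polymerising.

Step 7
Reactants: 10 (E)-1-ethoxyhenicos-16-en-1-yne; 15 pentacarbonyl[(1-ethoxyvinyl)(methoxy)carbene]chromium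
Product: 17 2,5-diethoxy-4-methoxy-3-[(E)-nonadec-14-enyl]phenol, via tricarbonyl(η6-arene)chromium complex 16 (not isolated)
Conditions: 15 (1.5 equiv), THF (0.05 M, degassed), 55 °C, Ar; then air, 20 °C
Reagents that add atoms: none
Why: Proposed new method: on warming, 15 loses one CO (or the electron-rich alkyne attacks the carbene carbon directly, as ynamines do) and 10 inserts into the Cr=C bond so that its chain-bearing carbon joins the carbene carbon (C3–C4) and its ethoxy-bearing carbon becomes the new carbene centre, where a CO ligand inserts (C1–C2) to give a chromium-bound dienylketene. Ring A, a six-membered carbocycle, is then closed by 6π-electrocyclisation of this ketene onto the CH2 terminus of the ethoxyvinyl group (C1–C6), and enolisation of the cyclohexadienone delivers the phenol as Cr(CO)3 complex 16, which air demetallates; no stereocentre is formed. The closest known reaction types are the Dötz benzannulation of alkenyl(alkoxy)carbene chromium complexes with alkynes, the regiodefined insertion of ynamines into such carbenes and the thermal ring closure of dienyl(alkoxy)carbene chromium complexes to ortho-alkoxyphenols, but an ynol ether has not been paired with a 1-alkoxyvinyl carbene. The step needs the regiochemistry that puts the ethoxy carbon of 10 next to the CO-derived C1, and the ketene-acetal-like polarisation of the ynol ether (nucleophilic at the chain carbon, which seeks the electrophilic carbene carbon) should secure it; the opposite sense would show up after step 8 as a 2,6-diethoxyquinone. It also needs CO insertion to outpace cyclopentannulation or furan formation from the doubly oxygen-stabilised vinylcarbene, which a chromium alkoxycarbene in a donor solvent favours but which is the untested point. The neutral medium at 55 °C should leave the isolated E-olefin and the ynol ether (well below its retro-ene temperature) unchanged.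

Step 8
Reactants: 17 2,5-diethoxy-4-methoxy-3-[(E)-nonadec-14-enyl]phenol
Product: 18 2,5-diethoxy-3-[(E)-nonadec-14-enyl]-1,4-benzoquinone
Conditions: (NH4)2Ce(NO3)6 (2.2 equiv), MeCN/H2O, 0 °C
Reagents that add atoms: water, O
Why: Oxidative demethylation of a para-methoxyphenol by tetravalent cerium: after two one-electron oxidations water adds at C4 and methanol leaves, giving the para-quinone; the isolated olefin should survive the brief cold treatment.

Step 9
Reactants: 18 2,5-diethoxy-3-[(E)-nonadec-14-enyl]-1,4-benzoquinone
Product: 20 2,5-dihydroxy-3-[(E)-nonadec-14-enyl]-1,4-benzoquinone (target), via disodium quinonediolate 19 (not isolated)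
Conditions: 2 M NaOH, EtOH, 70 °C; then 2 M HCl, 0 °C
Reagents that add atoms: sodium hydroxide, [Na+].[OH-] (sodium held only in 19)
Why: Both ethoxy groups are vinylogous esters and are displaced by hydroxide through addition–elimination at C2 and C5; the stable dianion 19 is then protonated, as in the usual hydrolysis of 2,5-dialkoxy-3-alkylbenzoquinones.

**Compound list**

1 | myristelaidic acid, (E)-tetradec-9-enoic acid | CCCC/C=C/CCCCCCCC(=O)O | starting material
2 | (E)-tetradec-9-en-1-ol | CCCC/C=C/CCCCCCCCO | intermediate
3 | (E)-14-bromotetradec-5-ene | CCCC/C=C/CCCCCCCCBr | intermediate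
4 | 1-bromo-5-chloropentane | ClCCCCCBr | starting material
5 | (E)-tetradec-9-enylmagnesium bromide | CCCC/C=C/CCCCCCCC[Mg]Br | intermediate (not isolated)
6 | (E)-19-chlorononadec-5-ene | CCCC/C=C/CCCCCCCCCCCCCCl | intermediate
7 | (E)-19-iodononadec-5-ene | CCCC/C=C/CCCCCCCCCCCCCI | intermediate
8 | ethoxyacetylene | C#COCC | starting material
9 | lithium ethoxyacetylide | [Li]C#COCC | intermediate (not isolated)
10 | (E)-1-ethoxyhenicos-16-en-1-yne | CCCC/C=C/CCCCCCCCCCCCCC#COCC | intermediate
11 | ethyl vinyl ether | C=COCC | starting material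
12 | chromium hexacarbonyl | O=C=[Cr](=C=O)(=C=O)(=C=O)(=C=O)=C=O | starting material
13 | 1-ethoxyvinyllithium | [Li]C(=C)OCC | intermediate (not isolated)
14 | lithium pentacarbonyl(2-ethoxyacryloyl)chromate | [Li+].[O-]C(C(=C)OCC)=[Cr](=C=O)(=C=O)(=C=O)(=C=O)=C=O | intermediate (not isolated)
15 | pentacarbonyl[(1-ethoxyvinyl)(methoxy)carbene]chromium | COC(=[Cr](=C=O)(=C=O)(=C=O)(=C=O)=C=O)C(=C)OCC | intermediate
16 | tricarbonyl[η6-2,5-diethoxy-4-methoxy-3-((E)-nonadec-14-enyl)phenol]chromium (arene η6-bound to Cr, SMILES written as two parts) | CCCC/C=C/CCCCCCCCCCCCCc1c(OCC)c(O)cc(OCC)c1OC.O=C=[Cr](=C=O)=C=O | intermediate (not isolated)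
17 | 2,5-diethoxy-4-methoxy-3-[(E)-nonadec-14-enyl]phenol | CCCC/C=C/CCCCCCCCCCCCCc1c(OCC)c(O)cc(OCC)c1OC | intermediate
18 | 2,5-diethoxy-3-[(E)-nonadec-14-enyl]-1,4-benzoquinone | CCCC/C=C/CCCCCCCCCCCCCC1=C(OCC)C(=O)C=C(OCC)C1=O | intermediate
19 | disodium 3-[(E)-nonadec-14-enyl]-1,4-benzoquinone-2,5-diolate | CCCC/C=C/CCCCCCCCCCCCCC1=C([O-])C(=O)C=C([O-])C1=O.[Na+].[Na+] | intermediate (not isolated)
20 | 2,5-dihydroxy-3-[(E)-nonadec-14-enyl]-1,4-benzoquinone | CCCC/C=C/CCCCCCCCCCCCCC1=C(O)C(=O)C=C(O)C1=O | target

**Step count**

Total: 9 steps. Longest linear sequence: 8 steps (steps 1–5, then 7–9); step 6 is a one-step branch.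

**Steps most likely to fail**

Step 7 (proposed new method). The doubly oxygen-stabilised vinylcarbene may be too stable to insert CO, so the reaction could stall after alkyne insertion or drift to five-membered-ring products. Insertion of 10 in the reverse orientation and oligomerisation of the ynol ether at chromium are the other failure paths. The fallback uses known chemistry, sets out from iodide 7 and returns at 19 (and so 20). 1,2,4,5-Tetramethoxybenzene is lithiated between two methoxy groups (n-BuLi, THF/HMPA, −40 → 0 °C) to 2,3,5,6-tetramethoxyphenyllithium F1, which is alkylated by 7 to 1,2,4,5-tetramethoxy-3-[(E)-nonadec-14-enyl]benzene F2. Oxidation with (NH4)2Ce(NO3)6 in MeCN/H2O gives 2,5-dimethoxy-3-[(E)-nonadec-14-enyl]-1,4-benzoquinone F3, and the hydroxide treatment of step 9 converts F3 into 19, which is acidified to 20.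

Step 6. Residual tert-butyllithium may add to Cr(CO)6 in competition, and the β-unsubstituted, acrylate-like carbene complex may polymerise or suffer conjugate addition during methylation and concentration. The fallback reaches the same dienylketene without chromium; it sets out from 1-ethoxyvinyllithium 13 and iodide 7 and returns at phenol 17, bypassing steps 5 and 7. Reagent 13 adds to one carbonyl of diethyl squarate (THF, −78 °C) to give lithium 2,3-diethoxy-1-(1-ethoxyvinyl)-4-oxocyclobut-2-en-1-olate F4, which is methylated in the same flask with MeOTf to 2,3-diethoxy-4-(1-ethoxyvinyl)-4-methoxycyclobut-2-en-1-one F5. Iodide 7 is turned by lithium–iodine exchange (t-BuLi, Et2O/pentane, −78 °C) into (E)-nonadec-14-enyllithium F6, which adds 1,2 to the carbonyl of F5 to give lithium 2,3-diethoxy-4-(1-ethoxyvinyl)-4-methoxy-1-[(E)-nonadec-14-enyl]cyclobut-2-en-1-olate F7. Treatment with (CF3CO)2O and then aqueous NaHCO3 effects the allylic transposition with loss of ethanol to 2-ethoxy-4-(1-ethoxyvinyl)-4-methoxy-3-[(E)-nonadec-14-enyl]cyclobut-2-en-1-one F8. Heating F8 in toluene at 110 °C opens the four-membered ring to the dienylketene, which closes ring A by 6π-electrocyclisation and enolises to 17.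

Step 5. Substitution by the weakly nucleophilic, aggregated acetylide at the long-chain iodide may be slow, with E2 elimination competing and the ynol ether hydrating to an ester on work-up. The fallback sets out from iodide 7 and returns at target 20, bypassing steps 5 to 9. Kornblum oxidation of 7 (DMSO, NaHCO3, 110 °C) gives (E)-nonadec-14-enal F9. Organocatalytic reductive C-alkylation of commercial 2,5-dihydroxy-1,4-benzoquinone (used in excess) with F9 and Hantzsch ester (L-proline cat., CH2Cl2, 20 °C) proceeds by Knoevenagel condensation and hydride transfer to the quinone methide, giving 20 directly.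

**Further compounds**

F1 | step 7 | 2,3,5,6-tetramethoxyphenyllithium | [Li]c1c(OC)c(OC)cc(OC)c1OC
F2 | step 7 | 1,2,4,5-tetramethoxy-3-[(E)-nonadec-14-enyl]benzene | CCCC/C=C/CCCCCCCCCCCCCc1c(OC)c(OC)cc(OC)c1OC
F3 | step 7 | 2,5-dimethoxy-3-[(E)-nonadec-14-enyl]-1,4-benzoquinone | CCCC/C=C/CCCCCCCCCCCCCC1=C(OC)C(=O)C=C(OC)C1=O
F4 | step 6 | lithium 2,3-diethoxy-1-(1-ethoxyvinyl)-4-oxocyclobut-2-en-1-olate (racemic) | [Li+].[O-]C1(C(=C)OCC)C(OCC)=C(OCC)C1=O
F5 | step 6 | 2,3-diethoxy-4-(1-ethoxyvinyl)-4-methoxycyclobut-2-en-1-one (racemic) | COC1(C(=C)OCC)C(OCC)=C(OCC)C1=O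
F6 | step 6 | (E)-nonadec-14-enyllithium | CCCC/C=C/CCCCCCCCCCCCC[Li]
F7 | step 6 | lithium 2,3-diethoxy-4-(1-ethoxyvinyl)-4-methoxy-1-[(E)-nonadec-14-enyl]cyclobut-2-en-1-olate (mixture of diastereomers) | [Li+].[O-]C1(CCCCCCCCCCCCC/C=C/CCCC)C(OCC)=C(OCC)C1(OC)C(=C)OCC
F8 | step 6 | 2-ethoxy-4-(1-ethoxyvinyl)-4-methoxy-3-[(E)-nonadec-14-enyl]cyclobut-2-en-1-one (racemic) | CCOC1=C(CCCCCCCCCCCCC/C=C/CCCC)C(OC)(C(=C)OCC)C1=O
F9 | step 5 | (E)-nonadec-14-enal | CCCC/C=C/CCCCCCCCCCCCC=O
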